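**Strategy**

The route rests on a disconnection of the 1,2-dioxine ring (O1–O2–C3–C4=C5–C6) at C3–C4. Because C3 is the β-carbon of the acetate side chain, the ring is a cyclised β-peroxy ester: a C4 alkenyl radical adds in Michael sense to a β-peroxyacrylate that is tied to C6 through the O–O bond. One operation closes the dioxine ring (6-exo-trig), makes the C3–C4 bond and sets C3 (3R) under control of a chelated oxazolidinone auxiliary. The precursor is an acyclic mixed peroxyketal: a vinyl iodide on C6 and a β-peroxyacryloyl imide on the peroxide oxygen. C6, an acid-labile ketal centre, is set last by ketal equilibration in methanol.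

Key step: step 10

Remark (numbering): the ring atoms are called O1, O2, C3, C4, C5, C6 as in the 3,6-dihydro-1,2-dioxin name, and the same labels are used for these atoms in the acyclic precursors.
Remark (assumption): the peroxyketal carbon C6 is assumed to epimerise by ketal exchange in Lewis-acidic methanol while C3 does not; C6 is therefore carried as a mixture (no descriptor at this atom in the SMILES of 11, 17 and 18) and fixed in the last step by equilibration and separation of the two C6 epimers.
Remark (drawing): the cyclopentadienyl rings of 9 are written σ-bonded in SMILES.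

**Route**

Step 1
Reactants: 1 (8E,10E)-dodeca-8,10-dien-1-ol
Product: 2 (2E,4E)-12-bromododeca-2,4-diene
Conditions: CBr4, PPh3, CH2Cl2, 0 °C
Reagents that add atoms: carbon tetrabromide BrC(Br)(Br)Br
Why: The Appel reaction turns the primary alcohol into the bromide under neutral conditions that leave the (E,E)-diene untouched.

Step 2
Reactants: 2 (2E,4E)-12-bromododeca-2,4-diene; 3 ethyl 7-bromoheptanoate
Product: 5 ethyl (15E,17E)-nonadeca-15,17-dienoate, via dienylmagnesium bromide 4 (not isolated)
Conditions: Mg, THF, 40 °C; then 3, Li2CuCl4 (3 mol %), NMP, THF, 0 °C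
Reagents that add atoms: none
Why: Copper-catalysed alkyl–alkyl Grignard cross-coupling (Kochi reaction) should join the two primary carbons faster than the Grignard reagent attacks the ethyl ester at 0 °C in the presence of NMP.

Step 3
Reactants: 5 ethyl (15E,17E)-nonadeca-15,17-dienoate
Product: 6 (15E,17E)-N-methoxy-N-methylnonadeca-15,17-dienamide
Conditions: MeNH(OMe)·HCl, i-PrMgCl, THF, −20 to 0 °C
Reagents that add atoms: N,O-dimethylhydroxylamine hydrochloride Cl.CNOC
Why: Aminolysis of the ester by the magnesium amide of N,O-dimethylhydroxylamine gives the Weinreb amide.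

Step 4
Reactants: 6 (15E,17E)-N-methoxy-N-methylnonadeca-15,17-dienamide
Product: 7 (17E,19E)-henicosa-17,19-dien-1-yn-3-one
Conditions: HC≡CMgBr, THF, 0 °C; quench into cold aq. NaHSO4
Reagents that add atoms: ethynylmagnesium bromide C#C[Mg]Br
Why: In the Weinreb ketone synthesis the chelated tetrahedral intermediate prevents over-addition, and the acidic quench keeps the liberated amine from adding to the terminal ynone.

Step 5
Reactants: 7 (17E,19E)-henicosa-17,19-dien-1-yn-3-one
Product: 8 (17E,19E)-3,3-dimethoxyhenicosa-17,19-dien-1-yne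
Conditions: HC(OMe)3, MeOH, p-TsOH·H2O (cat.), 23 °C
Reagents that add atoms: trimethyl orthoformate COC(OC)OC; methanol CO
Why: Acid-catalysed ketalisation is driven by the orthoformate as water scavenger, and without base methanol should not add to the alkyne.

Step 6
Reactants: 8 (17E,19E)-3,3-dimethoxyhenicosa-17,19-dien-1-yne
Product: 10 (1E,17E,19E)-1-iodo-3,3-dimethoxyhenicosa-1,17,19-triene, via alkenylzirconocene chloride 9 (not isolated)
Conditions: Cp2Zr(H)Cl, THF, 23 °C; then I2, −78 °C
Reagents that add atoms: iodine II
Why: Hydrozirconation of the terminal alkyne is syn and places zirconium on the terminal carbon, iodinolysis proceeds with retention to the (E)-vinyl iodide, and the terminal alkyne should react faster than the internal diene.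

Step 7
Reactants: 10 (1E,17E,19E)-1-iodo-3,3-dimethoxyhenicosa-1,17,19-triene
Product: 11 (1E,17E,19E)-3-hydroperoxy-1-iodo-3-methoxyhenicosa-1,17,19-triene (racemic)
Conditions: H2O2 (anhydrous, in Et2O), PPTS (cat.), 0 °C
Reagents that add atoms: hydrogen peroxide OO
Why: In this acid-catalysed perhydrolysis of a ketal the methoxy-stabilised allyl cation is trapped at its oxocarbenium carbon by H2O2 to give the α-methoxy hydroperoxide, and C6 is formed racemic on purpose because it is reset in step 11.

Step 8
Reactants: 12 (4S)-4-(diphenylmethyl)-1,3-oxazolidin-2-one; 13 prop-2-ynoic acid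
Product: 16 (4S)-4-(diphenylmethyl)-3-(prop-2-ynoyl)-1,3-oxazolidin-2-one, via prop-2-ynoyl chloride 14 (not isolated), via lithium oxazolidinide 15 (not isolated)
Conditions: 13, 1-chloro-N,N,2-trimethylprop-1-en-1-amine, CH2Cl2, 0 °C; 12, n-BuLi, THF, −78 °C; then combine, −78 °C
Reagents that add atoms: none
Why: N-Acylation of the lithiated oxazolidinone by an acid chloride that is made with an α-chloroenamine under neutral conditions avoids HCl addition to the alkyne.

Step 9
Reactants: 11 (1E,17E,19E)-3-hydroperoxy-1-iodo-3-methoxyhenicosa-1,17,19-triene (racemic); 16 (4S)-4-(diphenylmethyl)-3-(prop-2-ynoyl)-1,3-oxazolidin-2-one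
Product: 17 (4S)-4-(diphenylmethyl)-3-[(2E)-3-{[(1E,17E,19E)-1-iodo-3-methoxyhenicosa-1,17,19-trien-3-yl]peroxy}prop-2-enoyl]-1,3-oxazolidin-2-one (both C6 epimers)
Conditions: N-methylmorpholine (10 mol %), CH2Cl2, 0 °C
Reagents that add atoms: none
Why: Amine-catalysed oxa-Michael addition of the hydroperoxide to the ynoyl imide is the reaction by which alcohols give (E)-β-alkoxyacrylates; the tertiary hydroperoxide has no α-hydrogen and tolerates the amine, and the E geometry fixes which face of C3 is open in step 10.

Step 10
Reactants: 17 (4S)-4-(diphenylmethyl)-3-[(2E)-3-{[(1E,17E,19E)-1-iodo-3-methoxyhenicosa-1,17,19-trien-3-yl]peroxy}prop-2-enoyl]-1,3-oxazolidin-2-one (both C6 epimers)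
Product: 18 (4S)-4-(diphenylmethyl)-3-({(3R)-6-methoxy-6-[(14E,16E)-octadeca-14,16-dien-1-yl]-3,6-dihydro-1,2-dioxin-3-yl}acetyl)-1,3-oxazolidin-2-one (both C6 epimers)
Conditions: MgBr2·OEt2 (2 equiv), Bu3SnH (slow addition), Et3B, air, CH2Cl2, −78 °C
Reagents that add atoms: none
Why: Proposed new method: Bu3Sn• abstracts iodine from 17 to give the bent C4 σ-vinyl radical, whose E and Z forms interconvert quickly, so that the Z form adds to C3, the β-carbon of the magnesium-chelated β-peroxyacryloyl imide, and the resulting α-acyl radical is reduced by Bu3SnH. The closest known reaction types are 6-exo cyclisations of vinyl and aryl radicals onto β-alkoxyacrylates and Lewis-acid-chelated radical conjugate additions to N-enoyl oxazolidinones, neither of which has been shown through an O–O tether. The 1,2-dioxine ring closes in the 6-exo-trig mode with the C4=C5 bond inside the new ring. C3 is controlled by the auxiliary: in the s-cis imide with both carbonyl groups on magnesium the diphenylmethyl group of the (4S)-oxazolidinone covers the Re face of C3, so C4 should add to the Si face and give 3R in both C6 epimers, while C6 is not controlled here. The step needs addition to outrun 1,5-hydrogen transfer from the OCH3 group, premature reduction of the vinyl radical and 3-exo attack of the α-acyl radical on the O–O bond; the doubly activated acceptor six atoms from the radical, the low temperature and the slow addition of Bu3SnH should secure this, and the neutral conditions spare the base-labile C3–H peroxide and the chain diene. Any 3S product is a diastereomer while the auxiliary is attached and is removed by chromatography.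

Step 11
Reactants: 18 (4S)-4-(diphenylmethyl)-3-({(3R)-6-methoxy-6-[(14E,16E)-octadeca-14,16-dien-1-yl]-3,6-dihydro-1,2-dioxin-3-yl}acetyl)-1,3-oxazolidin-2-one (both C6 epimers)
Product: 19 xestin B, methyl {(3R,6S)-6-methoxy-6-[(14E,16E)-octadeca-14,16-dien-1-yl]-3,6-dihydro-1,2-dioxin-3-yl}acetate
Conditions: Sm(OTf)3, MeOH, 23 °C; chromatography on SiO2, (6R) epimer returned to the same conditions
Reagents that add atoms: methanol CO
Why: Lanthanide-triflate-catalysed methanolysis of the chelated N-acyl oxazolidinone gives the methyl ester without base (base would trigger Kornblum–DeLaMare cleavage of the dioxine), and the same Lewis-acidic methanol should exchange the ketal through the cyclic peroxycarbenium ion, so that C6 equilibrates with C3 untouched and the (6S) epimer, with OMe trans to the C3 side chain, is separated while the (6R) epimer is recycled.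

**Compound list**

1 | (8E,10E)-dodeca-8,10-dien-1-ol | C/C=C/C=C/CCCCCCCO | starting material
2 | (2E,4E)-12-bromododeca-2,4-diene | C/C=C/C=C/CCCCCCCBr | intermediate
3 | ethyl 7-bromoheptanoate | CCOC(=O)CCCCCCBr | starting material
4 | [(8E,10E)-dodeca-8,10-dien-1-yl]magnesium bromide | C/C=C/C=C/CCCCCCC[Mg]Br | intermediate
5 | ethyl (15E,17E)-nonadeca-15,17-dienoate | CCOC(=O)CCCCCCCCCCCCC/C=C/C=C/C | intermediate
6 | (15E,17E)-N-methoxy-N-methylnonadeca-15,17-dienamide | CON(C)C(=O)CCCCCCCCCCCCC/C=C/C=C/C | intermediate
7 | (17E,19E)-henicosa-17,19-dien-1-yn-3-one | C#CC(=O)CCCCCCCCCCCCC/C=C/C=C/C | intermediate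
8 | (17E,19E)-3,3-dimethoxyhenicosa-17,19-dien-1-yne | C#CC(OC)(OC)CCCCCCCCCCCCC/C=C/C=C/C | intermediate
9 | chlorobis(cyclopentadienyl)[(1E,17E,19E)-3,3-dimethoxyhenicosa-1,17,19-trien-1-yl]zirconium | Cl[Zr](/C=C/C(OC)(OC)CCCCCCCCCCCCC/C=C/C=C/C)(C1C=CC=C1)C1C=CC=C1 | intermediate
10 | (1E,17E,19E)-1-iodo-3,3-dimethoxyhenicosa-1,17,19-triene | I/C=C/C(OC)(OC)CCCCCCCCCCCCC/C=C/C=C/C | intermediate
11 | (1E,17E,19E)-3-hydroperoxy-1-iodo-3-methoxyhenicosa-1,17,19-triene (racemic) | I/C=C/C(OC)(OO)CCCCCCCCCCCCC/C=C/C=C/C | intermediate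
12 | (4S)-4-(diphenylmethyl)-1,3-oxazolidin-2-one | O=C1N[C@@H](C(c2ccccc2)c2ccccc2)CO1 | starting material
13 | prop-2-ynoic acid | C#CC(=O)O | starting material
14 | prop-2-ynoyl chloride | C#CC(=O)Cl | intermediate
15 | lithium (4S)-4-(diphenylmethyl)-2-oxo-1,3-oxazolidin-3-ide | [Li+].O=C1[N-][C@@H](C(c2ccccc2)c2ccccc2)CO1 | intermediate
16 | (4S)-4-(diphenylmethyl)-3-(prop-2-ynoyl)-1,3-oxazolidin-2-one | C#CC(=O)N1[C@@H](C(c2ccccc2)c2ccccc2)COC1=O | intermediate
17 | (4S)-4-(diphenylmethyl)-3-[(2E)-3-{[(1E,17E,19E)-1-iodo-3-methoxyhenicosa-1,17,19-trien-3-yl]peroxy}prop-2-enoyl]-1,3-oxazolidin-2-one (both C6 epimers) | C/C=C/C=C/CCCCCCCCCCCCCC(OC)(/C=C/I)OO/C=C/C(=O)N1[C@@H](C(c2ccccc2)c2ccccc2)COC1=O | intermediate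
18 | (4S)-4-(diphenylmethyl)-3-({(3R)-6-methoxy-6-[(14E,16E)-octadeca-14,16-dien-1-yl]-3,6-dihydro-1,2-dioxin-3-yl}acetyl)-1,3-oxazolidin-2-one (both C6 epimers) | C/C=C/C=C/CCCCCCCCCCCCCC1(OC)C=C[C@@H](CC(=O)N2[C@@H](C(c3ccccc3)c3ccccc3)COC2=O)OO1 | intermediate
19 | xestin B, methyl {(3R,6S)-6-methoxy-6-[(14E,16E)-octadeca-14,16-dien-1-yl]-3,6-dihydro-1,2-dioxin-3-yl}acetate | C/C=C/C=C/CCCCCCCCCCCCC[C@@]1(OC)C=C[C@@H](CC(=O)OC)OO1 | target

**Count and risks**

Total step count: 11. Longest linear sequence: 10 steps (steps 1 to 7 and 9 to 11).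

Steps most likely to fail:

Step 10 (key step). The vinyl radical may be reduced or may translocate by 1,5-hydrogen transfer before it cyclises. Tin or carbon radicals may attack the O–O bond, the Lewis acid may ionise the acyclic peroxyketal, and face selection at C3 may be poor. The fallback uses known chemistry and closes the same ring at O2–C3 by conjugate addition of the hydroperoxide; it sets out from 8 and comes back at 19. Sonogashira coupling of 8 with methyl (Z)-3-iodoacrylate (PdCl2(PPh3)2, CuI, Et3N) should give methyl (2Z,20E,22E)-6,6-dimethoxytetracosa-2,20,22-trien-4-ynoate F1. Semi-reduction of the conjugated alkyne with zinc activated by Cu(OAc)2 and AgNO3 in MeOH/H2O (Boland reduction), which spares the chain diene, should give methyl (2Z,4Z,20E,22E)-6,6-dimethoxytetracosa-2,4,20,22-tetraenoate F2. Perhydrolysis as in step 7 should give methyl (2Z,4Z,20E,22E)-6-hydroperoxy-6-methoxytetracosa-2,4,20,22-tetraenoate F3. Et2NH (cat.) in CF3CH2OH at 0 °C for a short time should close the dioxine by 6-exo oxa-Michael addition of the hydroperoxide to C3. This gives methyl {6-methoxy-6-[(14E,16E)-octadeca-14,16-dien-1-yl]-3,6-dihydro-1,2-dioxin-3-yl}acetate as the mixture of all stereoisomers at C3 and C6, F4. Ketal equilibration (PPTS, MeOH), separation of the C6 epimers on silica and of the enantiomers on a chiral stationary phase then return 19.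

Step 9. The amine catalyst may oligomerise the ynoyl imide 16, or the vinyl peroxide 17 may be lost by O–O cleavage before it is isolated; partial formation of the Z isomer would also erode step 10. The fallback replaces alkyne addition by nucleophilic vinylic substitution; it sets out from 11 and 12 and comes back at 17. Acylation of lithiated 12 with (E)-3-chloroacryloyl chloride, made from commercial (E)-3-chloroacrylic acid and (COCl)2, should give (4S)-3-[(2E)-3-chloroprop-2-enoyl]-4-(diphenylmethyl)-1,3-oxazolidin-2-one F5, an acceptor that can be stored. Treatment of 11 and F5 with Cs2CO3 in MeCN at 0 °C should give 17 by addition–elimination with retention of the E geometry.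

Step 11. Methanolysis of the hindered imide may be slow, the Lewis acid may open or degrade the peroxyketal, or the equilibrium may lie on the side of the (6R) epimer. The fallback leaves the auxiliary out and carries the methyl ester from the start; it sets out from 11 and comes back at 19. Methyl propiolate and 11 with N-methylmorpholine (cat.) should give methyl (2E)-3-{[(1E,17E,19E)-1-iodo-3-methoxyhenicosa-1,17,19-trien-3-yl]peroxy}prop-2-enoate F6. The radical cyclisation of step 10 without Lewis acid (Bu3SnH, Et3B, air, toluene, −40 °C) should then give the stereoisomer mixture F4 directly as the methyl ester, so no ester exchange is needed. A brief PPTS/MeOH equilibration and chromatography on silica and then on a chiral stationary phase give 19.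

Further compounds
F1 | step 10 | methyl (2Z,20E,22E)-6,6-dimethoxytetracosa-2,20,22-trien-4-ynoate | COC(=O)/C=C\C#CC(OC)(OC)CCCCCCCCCCCCC/C=C/C=C/C
F2 | step 10 | methyl (2Z,4Z,20E,22E)-6,6-dimethoxytetracosa-2,4,20,22-tetraenoate | COC(=O)/C=C\C=C/C(OC)(OC)CCCCCCCCCCCCC/C=C/C=C/C
F3 | step 10 | methyl (2Z,4Z,20E,22E)-6-hydroperoxy-6-methoxytetracosa-2,4,20,22-tetraenoate (racemic) | COC(=O)/C=C\C=C/C(OC)(OO)CCCCCCCCCCCCC/C=C/C=C/C
F4 | step 10 | methyl {6-methoxy-6-[(14E,16E)-octadeca-14,16-dien-1-yl]-3,6-dihydro-1,2-dioxin-3-yl}acetate (all stereoisomers at C3 and C6) | C/C=C/C=C/CCCCCCCCCCCCCC1(OC)C=CC(CC(=O)OC)OO1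
F5 | step 9 | (4S)-3-[(2E)-3-chloroprop-2-enoyl]-4-(diphenylmethyl)-1,3-oxazolidin-2-one | Cl/C=C/C(=O)N1[C@@H](C(c2ccccc2)c2ccccc2)COC1=O
F6 | step 11 | methyl (2E)-3-{[(1E,17E,19E)-1-iodo-3-methoxyhenicosa-1,17,19-trien-3-yl]peroxy}prop-2-enoate (racemic) | C/C=C/C=C/CCCCCCCCCCCCCC(OC)(/C=C/I)OO/C=C/C(=O)OC
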